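## Retrosynthetic overview

1. The target arises by reductive O–O cleavage of a cis-fused 1,2-dioxane/γ-lactone (plakortolide-type endoperoxide), the step by which seco-lactones of this family are thought to form in nature.
2. Ring B (γ-lactone) comes from 5-exo lactonisation of the carboxylic acid onto C4 of a 3,6-dihydro-1,2-dioxine, run as a catalyst-controlled iodolactonisation that also selects one enantiomer (kinetic resolution).
3. Ring A (1,2-dioxine) comes from [4+2] addition of singlet oxygen to (3E,5E)-4,6-dimethyldocosa-3,5-dienoic acid; the E,E geometry fixes the C3/C6 relative configuration.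
4. The dienoic acid comes from 1-octadecyne by two iterative Zr-catalysed methylaluminations (alkenyl iodide, enyne, dienylalanate plus ethylene oxide) and oxidation of the resulting homoallylic dienol.
5. Ring order: ring A first, ring B second (same flask), then ring A is opened; only ring B remains in the target.

The step 5 catalyst, hydroquinidine or hydroquinine 1,4-phthalazinediyl diether, is chosen to be the pseudoenantiomer that lactonises the (3S,6R)-acid faster; a test run settles the choice.

Carbon labels C1–C6 in the Why lines are those of the dienoic acid chain (C1 = carboxyl carbon; C3, C4 and C6 become the three stereocentres).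

## Route

Step 1
Reactants: 1 1-octadecyne
Product: 3 (E)-1-iodo-2-methyloctadec-1-ene, via alkenylalane 2 (not isolated)
Conditions: Me3Al (2.0 equiv), Cp2ZrCl2 (0.25 equiv), CH2Cl2, 0 °C to rt; then I2 (1.2 equiv), THF, −30 to 0 °C
Reagents that add atoms: trimethylaluminium, C[Al](C)C; iodine, II
Why: Negishi Zr-catalysed carboalumination delivers Me and Al syn across the terminal alkyne with Al on the terminal carbon, and iodinolysis of the C–Al bond goes with retention, so the trisubstituted alkene (the later C5=C6) is E (typically ≥98:2).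

Step 2
Reactants: 3 (E)-1-iodo-2-methyloctadec-1-ene; 4 ethynylmagnesium bromide
Product: 6 (E)-4-methylicos-3-en-1-yne, via ethynylzinc bromide 5 (not isolated)
Conditions: 4 (2 equiv), ZnBr2 (2 equiv), THF, 0 °C; then 3, Pd(PPh3)4 (3 mol %), THF, rt
Reagents that add atoms: none
Why: Negishi alkynylation (Pd-catalysed coupling of the alkenyl iodide with the alkynylzinc) proceeds with retention of the E geometry and gives the free terminal enyne without a silyl protecting group.

Step 3
Reactants: 6 (E)-4-methylicos-3-en-1-yne; 7 ethylene oxide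
Product: 10 (3E,5E)-4,6-dimethyldocosa-3,5-dien-1-ol, via dienylalane 8 (not isolated), via lithium dienylalanate 9 (not isolated)
Conditions: Me3Al (2.5 equiv), Cp2ZrCl2 (0.25 equiv), CH2Cl2, rt; evaporate, hexane; n-BuLi (1.0 equiv), THF, −78 to 0 °C; 7 (3 equiv), −78 °C to rt; 1 M HCl
Reagents that add atoms: trimethylaluminium, C[Al](C)C
Why: A second Negishi carboalumination, chemoselective for the alkyne of the conjugated enyne, sets the later C3=C4 alkene E by the same syn Me–Al addition, and the lithium alkenylalanate formed with n-BuLi transfers its alkenyl group to ethylene oxide with retention, adding C1–C2 as the homoallylic alcohol.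

Step 4
Reactants: 10 (3E,5E)-4,6-dimethyldocosa-3,5-dien-1-ol
Product: 11 (3E,5E)-4,6-dimethyldocosa-3,5-dienoic acid
Conditions: 2,2,6,6-tetramethylpiperidin-1-oxyl (20 mol %), PhI(OAc)2 (2.2 equiv), MeCN/pH 7 phosphate buffer 1:1, 0 °C to rt
Reagents that add atoms: water, O
Why: Oxoammonium oxidation in buffered aqueous MeCN takes the primary alcohol through the aldehyde hydrate to the acid under near-neutral conditions, the way homoallylic alcohols are turned into β,γ-unsaturated acids, so the skipped position of the diene and both E geometries are kept.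

Step 5
Reactants: 11 (3E,5E)-4,6-dimethyldocosa-3,5-dienoic acid
Product: 13 (3R,4S,4aR,7aS)-3-hexadecyl-4-iodo-3,4a-dimethyltetrahydrofuro[3,2-c][1,2]dioxin-6(3H)-one, via racemic dioxine acid 12 (not isolated)
Conditions: O2, 5,10,15,20-tetraphenylporphyrin (0.5 mol %), white LED, CH2Cl2, 0 °C; Ar purge, SiO2 plug, 1H NMR assay of 12; then hydroquinidine or hydroquinine 1,4-phthalazinediyl diether (10 mol %, the pseudoenantiomer that gives 13), N-iodosuccinimide (in portions to ca. 45% conversion of 12), CHCl3/toluene 1:1, −40 °C, dark
Reagents that add atoms: dioxygen, O=O; N-iodosuccinimide, O=C1CCC(=O)N1I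
Why: Proposed new method: singlet oxygen adds suprafacially in a [4+2] cycloaddition to the s-cis (3E,5E)-diene, so the two outside groups (CH2CO2H on C3 and C16H33 on C6) end up cis on ring A and racemic 12 has the correct relative configuration; in the iodolactonisation the carboxylate can only close the cis-fused ring B by attacking C4 anti to an iodonium ion on the ring face opposite its own arm, so each enantiomer of 12 can use only one alkene face, and the cinchona catalyst, which binds the carboxylic acid and discriminates alkene faces in halolactonisation, should turn that facial preference into a kinetic resolution giving 13 from the (3S,6R) enantiomer, with C4a set by the cis ring fusion and the C–I centre by anti addition (closest known reaction types: singlet-oxygen diene cycloaddition followed by iodolactonisation of the dihydrodioxine acid, cinchona-catalysed enantioselective halolactonisation, desymmetrising halolactonisation of cyclohexadienylacetic acids, and kinetic resolution in cinchona-catalysed halocyclisation).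

Step 6
Reactants: 13 (3R,4S,4aR,7aS)-3-hexadecyl-4-iodo-3,4a-dimethyltetrahydrofuro[3,2-c][1,2]dioxin-6(3H)-one
Product: 15 (4S,5S)-4-hydroxy-5-[(2R)-2-hydroxy-2-methyloctadecyl]-5-methyloxolan-2-one, via peroxylactone 14 (not isolated)
Conditions: Bu3SnH (1.5 equiv), Et3B (0.2 equiv), air, toluene, 0 °C; then Zn dust (10 equiv), AcOH, rt
Reagents that add atoms: none
Why: Radical-chain tin hydride deiodination replaces C–I by C–H (the ring C5 radical is held away from the collinear geometry needed to attack the O–O bond, and halogenated cyclic peroxides are known to survive tin hydride), and Zn/AcOH then cleaves the O–O bond reductively, freeing the secondary (4S) and tertiary (2R) hydroxyl groups with retention and without touching the lactone, so no stereocentre is formed or lost.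

## Compound list

1 | 1-octadecyne | CCCCCCCCCCCCCCCCC#C | starting material
2 | dimethyl[(E)-2-methyloctadec-1-en-1-yl]alane | CCCCCCCCCCCCCCCC/C(C)=C/[Al](C)C | intermediate
3 | (E)-1-iodo-2-methyloctadec-1-ene | CCCCCCCCCCCCCCCC/C(C)=C/I | intermediate
4 | ethynylmagnesium bromide | C#C[Mg]Br | starting material
5 | ethynylzinc bromide | C#C[Zn]Br | intermediate
6 | (E)-4-methylicos-3-en-1-yne | CCCCCCCCCCCCCCCC/C(C)=C/C#C | intermediate
7 | ethylene oxide (oxirane) | C1CO1 | starting material
8 | [(1E,3E)-2,4-dimethylicosa-1,3-dien-1-yl]dimethylalane | CCCCCCCCCCCCCCCC/C(C)=C/C(C)=C/[Al](C)C | intermediate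
9 | lithium butyl[(1E,3E)-2,4-dimethylicosa-1,3-dien-1-yl]dimethylalanate | CCCCCCCCCCCCCCCC/C(C)=C/C(C)=C/[Al-](C)(C)CCCC.[Li+] | intermediate
10 | (3E,5E)-4,6-dimethyldocosa-3,5-dien-1-ol | CCCCCCCCCCCCCCCC/C(C)=C/C(C)=C/CCO | intermediate
11 | (3E,5E)-4,6-dimethyldocosa-3,5-dienoic acid | CCCCCCCCCCCCCCCC/C(C)=C/C(C)=C/CC(=O)O | intermediate
12 | rac-2-[(3S*,6R*)-6-hexadecyl-4,6-dimethyl-3,6-dihydro-1,2-dioxin-3-yl]acetic acid (racemate; the (3S,6R) enantiomer drawn is the one converted into 13) | CCCCCCCCCCCCCCCC[C@@]1(C)OO[C@@H](CC(=O)O)C(C)=C1 | intermediate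
13 | (3R,4S,4aR,7aS)-3-hexadecyl-4-iodo-3,4a-dimethyltetrahydrofuro[3,2-c][1,2]dioxin-6(3H)-one (cis-fused; I trans to the lactone oxygen) | CCCCCCCCCCCCCCCC[C@@](C)(O2)[C@@H](I)[C@]1(C)OC(=O)C[C@@H]1O2 | intermediate
14 | (3R,4aS,7aS)-3-hexadecyl-3,4a-dimethyltetrahydrofuro[3,2-c][1,2]dioxin-6(3H)-one (cis-fused peroxylactone) | CCCCCCCCCCCCCCCC[C@@](C)(O2)C[C@]1(C)OC(=O)C[C@@H]1O2 | intermediate
15 | (4S,5S)-4-hydroxy-5-[(2R)-2-hydroxy-2-methyloctadecyl]-5-methyloxolan-2-one | CCCCCCCCCCCCCCCC[C@@](C)(O)C[C@]1(C)OC(=O)C[C@@H]1O | target

## Step count and risks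

Total steps: 6. Longest linear sequence: 6 (fully linear from 1). Step 5 is capped at 50% yield by design.

First risk, step 5. Ene hydroperoxidation may compete with the [4+2] addition, and the selectivity factor of the resolution is unknown. The basic quinuclidine could also trigger Kornblum–DeLaMare opening of 12, although at −40 °C it is held as the carboxylate salt. The fallback replaces the chiral catalyst by a covalent auxiliary. 12 is isolated by chromatography after the photooxygenation and coupled with (S)-1-phenylethylamine (EDC·HCl, HOBt, CH2Cl2, 0 °C). This gives the diastereomeric amides N-[(1S)-1-phenylethyl]-2-[(3S,6R)-6-hexadecyl-4,6-dimethyl-3,6-dihydro-1,2-dioxin-3-yl]acetamide F1 and N-[(1S)-1-phenylethyl]-2-[(3R,6S)-6-hexadecyl-4,6-dimethyl-3,6-dihydro-1,2-dioxin-3-yl]acetamide F2, which are separated on silica. F1 is treated with I2 in THF/H2O at 0 °C; the amide oxygen closes onto the iodonium ion, and hydrolysis of the iminolactone releases the amine and gives 13, where the route is rejoined.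

Second risk, step 4. The β,γ-unsaturated aldehyde on the way to 11 can slip into conjugation, or the electron-rich diene can be attacked by the oxoammonium salt. The fallback changes the order of events so that the oxidation is done after the diene is gone. 10 is photooxygenated (O2, 5,10,15,20-tetraphenylporphyrin, light, CH2Cl2, 0 °C) to racemic 2-[(3S*,6R*)-6-hexadecyl-4,6-dimethyl-3,6-dihydro-1,2-dioxin-3-yl]ethan-1-ol F3. Its primary alcohol is then oxidised with the same oxoammonium system to 12, where the route is rejoined for the resolving iodolactonisation.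

Third risk, step 3. The alanate opening of ethylene oxide is the weakest C–C bond formation: it is slow, and alkyl instead of alkenyl transfer is possible. The fallback brings in C1–C2 at the acid oxidation level by enolate alkenylation. 6 is carboaluminated as before and alane 8 is quenched with I2 to give (1E,3E)-1-iodo-2,4-dimethylicosa-1,3-diene F4. Pd-catalysed coupling with commercial BrZnCH2CO2tBu (Pd(PPh3)4, THF/DMPU, 50 °C) gives tert-butyl (3E,5E)-4,6-dimethyldocosa-3,5-dienoate F5. The tert-butyl group is removed with Me3SiOTf/2,6-lutidine (CH2Cl2, 0 °C, then water) to give 11, where the route is rejoined; 10 and step 4 are bypassed.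

## Further compounds

F1 | step 5 | N-[(1S)-1-phenylethyl]-2-[(3S,6R)-6-hexadecyl-4,6-dimethyl-3,6-dihydro-1,2-dioxin-3-yl]acetamide | CCCCCCCCCCCCCCCC[C@@]1(C)OO[C@@H](CC(=O)N[C@@H](C)c2ccccc2)C(C)=C1
F2 | step 5 | N-[(1S)-1-phenylethyl]-2-[(3R,6S)-6-hexadecyl-4,6-dimethyl-3,6-dihydro-1,2-dioxin-3-yl]acetamide | CCCCCCCCCCCCCCCC[C@]1(C)OO[C@H](CC(=O)N[C@@H](C)c2ccccc2)C(C)=C1
F3 | step 4 | rac-2-[(3S*,6R*)-6-hexadecyl-4,6-dimethyl-3,6-dihydro-1,2-dioxin-3-yl]ethan-1-ol (racemate, one enantiomer drawn) | CCCCCCCCCCCCCCCC[C@@]1(C)OO[C@@H](CCO)C(C)=C1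
F4 | step 3 | (1E,3E)-1-iodo-2,4-dimethylicosa-1,3-diene | CCCCCCCCCCCCCCCC/C(C)=C/C(C)=C/I
F5 | step 3 | tert-butyl (3E,5E)-4,6-dimethyldocosa-3,5-dienoate | CCCCCCCCCCCCCCCC/C(C)=C/C(C)=C/CC(=O)OC(C)(C)C
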